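## Retrosynthetic overview

1. Target ⇒ open pentahydroxy bis-chalcone: both pyranone C2–O bonds are made last, in one flask, by a catalyst-controlled double oxa-Michael ring closure that sets both stereocentres.
2. Bis-chalcone ⇒ its penta-MOM ether ⇒ Suzuki union (the 3'–6'' biaryl bond) of a chalcone boronic acid with an iodochalcone.
3. Each chalcone ⇒ Claisen–Schmidt condensation of one common bis-MOM acetophenone (or its mono-iodide) with an aryl aldehyde.
4. Ring order: all four benzene rings are bought; the biaryl bond comes first, then ring C of unit 1, then ring C of unit 2.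

Unit 1 is the flavanone whose ring B (4'-methoxyphenyl) carries the biaryl bond at C3'. Unit 2 is the flavanone whose ring A carries it at C6'' and whose ring B is 4-hydroxyphenyl.

## Assumptions

- The target SMILES defines only C2 and C2'' (both S). The biaryl axis has no descriptor and is treated as not configurationally fixed.
- The three aryl building blocks listed as starting materials are taken as catalogue compounds.
- In step 7, the squaramide pseudoenantiomer that gives the 2S series is meant. The sense is checked once on 2',6'-dihydroxy-4'-methoxychalcone.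

## Route

Step 1
Reactants: 1 1-(2,6-dihydroxy-4-methoxyphenyl)ethan-1-one
Product: 2 1-[4-methoxy-2,6-bis(methoxymethoxy)phenyl]ethan-1-one
Conditions: NaH (2.6 equiv), MOMCl (2.6 equiv), DMF, 0 °C to rt
Reagents that add atoms: chloromethyl methyl ether (MOMCl), COCCl
Why: Williamson-type O-alkylation of both sodium phenoxides gives the bis-MOM ether, full deprotonation with NaH overcoming the hydrogen bond of the ortho-acyl phenols; no stereocentre is formed.

Step 2
Reactants: 2 1-[4-methoxy-2,6-bis(methoxymethoxy)phenyl]ethan-1-one; 3 (5-formyl-2-methoxyphenyl)boronic acid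
Product: 4 [2-methoxy-5-[(E)-3-[4-methoxy-2,6-bis(methoxymethoxy)phenyl]-3-oxoprop-1-en-1-yl]phenyl]boronic acid
Conditions: KOH (50% aq.), EtOH, 25 °C, 36 h; then citric acid to pH 5 at 0 °C
Reagents that add atoms: none
Why: Claisen–Schmidt condensation, in which the methyl ketone enolate adds to the non-enolisable aldehyde and E1cB dehydration gives the thermodynamic E-enone, while the boronic acid survives as its hydroxyboronate and the MOM acetals are base-stable.

Step 3
Reactants: 2 1-[4-methoxy-2,6-bis(methoxymethoxy)phenyl]ethan-1-one
Product: 5 1-[3-iodo-4-methoxy-2,6-bis(methoxymethoxy)phenyl]ethan-1-one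
Conditions: NIS (1.05 equiv), DMF, 25 °C, dark
Reagents that add atoms: N-iodosuccinimide (NIS), O=C1CCC(=O)N1I
Why: Electrophilic aromatic iodination at the only kind of free ring position (C3 and C5 are equivalent, each ortho/para to three alkoxy donors), with the twisted acetyl group deactivating little and one equivalent of NIS limiting the reaction to mono-iodination.

Step 4
Reactants: 5 1-[3-iodo-4-methoxy-2,6-bis(methoxymethoxy)phenyl]ethan-1-one; 6 4-(methoxymethoxy)benzaldehyde
Product: 7 (E)-1-[3-iodo-4-methoxy-2,6-bis(methoxymethoxy)phenyl]-3-[4-(methoxymethoxy)phenyl]prop-2-en-1-one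
Conditions: KOH (50% aq.), EtOH, 25 °C, 36 h
Reagents that add atoms: none
Why: Claisen–Schmidt condensation as in step 2, the aryl iodide and all MOM ethers being inert to KOH at 25 °C and the E-alkene being the thermodynamic product.

Step 5
Reactants: 4 [2-methoxy-5-[(E)-3-[4-methoxy-2,6-bis(methoxymethoxy)phenyl]-3-oxoprop-1-en-1-yl]phenyl]boronic acid; 7 (E)-1-[3-iodo-4-methoxy-2,6-bis(methoxymethoxy)phenyl]-3-[4-(methoxymethoxy)phenyl]prop-2-en-1-one
Product: 8 (E)-1-[4-methoxy-2,6-bis(methoxymethoxy)phenyl]-3-[4-methoxy-3-[6-methoxy-2,4-bis(methoxymethoxy)-3-[(E)-3-[4-(methoxymethoxy)phenyl]prop-2-enoyl]phenyl]phenyl]prop-2-en-1-one (penta-MOM bis-chalcone)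
Conditions: Pd(OAc)2 (5 mol%), 2-dicyclohexylphosphino-2',6'-dimethoxybiphenyl (10 mol%), K3PO4 (3 equiv), PhMe/H2O 10:1, degassed, 80 °C
Reagents that add atoms: none
Why: Suzuki–Miyaura cross-coupling, in which the bulky electron-rich biaryl phosphine lets zerovalent palladium (formed in situ from the divalent acetate) insert into the di-ortho-substituted aryl iodide and drives reductive elimination to the tri-ortho-substituted biaryl, while the fully MOM-capped chalcones have no free phenol and cannot cyclise in base; no stereocentre is formed.

Step 6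
Reactants: 8 penta-MOM bis-chalcone
Product: 9 (E)-1-(2,6-dihydroxy-4-methoxyphenyl)-3-[3-[2,4-dihydroxy-6-methoxy-3-[(E)-3-(4-hydroxyphenyl)prop-2-enoyl]phenyl]-4-methoxyphenyl]prop-2-en-1-one (pentahydroxy bis-chalcone)
Conditions: HCl (1.25 M in MeOH, 15 equiv), THF, 25 °C, dark; NaHCO3 quench at 0 °C
Reagents that add atoms: none
Why: Acid-catalysed methanolysis of the five aryl MOM acetals (transacetalisation to dimethoxymethane) is much faster at 25 °C than acid-catalysed ring closure of the freed 2',6'-dihydroxychalcones, so the open bis-chalcone is isolated with both alkenes still E; no stereocentre is formed.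

Step 7
Reactants: 9 pentahydroxy bis-chalcone
Product: 11 (2S,2''S)-5,5'',4'''-trihydroxy-7,4',7''-trimethoxy-3',6''-biflavanone, via mono-cyclised chalcone-flavanone 10 (not isolated)
Conditions: 3-[[3,5-bis(trifluoromethyl)phenyl]amino]-4-[(6'-methoxycinchonan-9-yl)amino]cyclobut-3-ene-1,2-dione (10 mol%; the epi-quinine- or epi-quinidine-derived pseudoenantiomer, chosen for the drawn configuration), CH2Cl2/PhMe 2:1 (0.02 M), 4 Å MS, −20 °C, 72 h, dark; then filtration through silica with 0.5% AcOH in the eluent
Reagents that add atoms: none
Why: Proposed new method: a site-selective, doubly enantioselective 6-endo-trig oxa-Michael cyclisation of a free 2',6'-dihydroxy bis-chalcone under bifunctional amine–squaramide catalysis, in which the quinuclidine nitrogen deprotonates the non-chelated ortho-phenol to a chiral ammonium phenoxide ion pair while the two squaramide N–H bonds hold the ketone oxygen (already activated and locked s-cis by the hydrogen bond from the second ortho-hydroxyl), so that the phenoxide oxygen is delivered to one enantiotopic face of the β-carbon and each C2 stereocentre is set as S by catalyst control alone (the two remote sites react independently, ring C of unit 1 first and then ring C of unit 2, where the aryl-flanked, more strongly chelated hydroxyl stays on the carbonyl and the unhindered hydroxyl closes the ring to give the 6''-linked skeleton); the chelated 5-hydroxy-4-ketone of the product, the weak base and the low temperature suppress retro-Michael opening and hence racemisation; the closest known reaction type is the cinchona thiourea- or squaramide-catalysed oxa-Michael closure of activated alkylidene β-keto ester chalcone surrogates to flavanones and, mechanistically, the chalcone isomerase reaction, neither shown for an unactivated bis-chalcone with two competing phenols.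

## Compound list

1 | 1-(2,6-dihydroxy-4-methoxyphenyl)ethan-1-one (2',6'-dihydroxy-4'-methoxyacetophenone) | CC(=O)c1c(O)cc(OC)cc1O | starting material
2 | 1-[4-methoxy-2,6-bis(methoxymethoxy)phenyl]ethan-1-one | CC(=O)c1c(OCOC)cc(OC)cc1OCOC | intermediate
3 | (5-formyl-2-methoxyphenyl)boronic acid | COc1ccc(C=O)cc1B(O)O | starting material
4 | [2-methoxy-5-[(E)-3-[4-methoxy-2,6-bis(methoxymethoxy)phenyl]-3-oxoprop-1-en-1-yl]phenyl]boronic acid | COCOc1cc(OC)cc(OCOC)c1C(=O)/C=C/c1ccc(OC)c(B(O)O)c1 | intermediate
5 | 1-[3-iodo-4-methoxy-2,6-bis(methoxymethoxy)phenyl]ethan-1-one | CC(=O)c1c(OCOC)cc(OC)c(I)c1OCOC | intermediate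
6 | 4-(methoxymethoxy)benzaldehyde | COCOc1ccc(C=O)cc1 | starting material
7 | (E)-1-[3-iodo-4-methoxy-2,6-bis(methoxymethoxy)phenyl]-3-[4-(methoxymethoxy)phenyl]prop-2-en-1-one | COCOc1ccc(/C=C/C(=O)c2c(OCOC)cc(OC)c(I)c2OCOC)cc1 | intermediate
8 | penta-MOM bis-chalcone (both alkenes E; biaryl bond between C3 of the 4-methoxyphenyl ring and the ring carbon flanked by OMe and OMOM) | COCOc1cc(OC)cc(OCOC)c1C(=O)/C=C/c1ccc(OC)c(-c2c(OC)cc(OCOC)c(C(=O)/C=C/c3ccc(OCOC)cc3)c2OCOC)c1 | intermediate
9 | pentahydroxy bis-chalcone (both alkenes E) | COc1cc(O)c(C(=O)/C=C/c2ccc(OC)c(-c3c(OC)cc(O)c(C(=O)/C=C/c4ccc(O)cc4)c3O)c2)c(O)c1 | intermediate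
10 | (2S)-2-[3-[2,4-dihydroxy-6-methoxy-3-[(E)-3-(4-hydroxyphenyl)prop-2-enoyl]phenyl]-4-methoxyphenyl]-5-hydroxy-7-methoxychroman-4-one (unit 1 closed, unit 2 still chalcone) | COc1cc(O)c2c(c1)O[C@H](c1ccc(OC)c(-c3c(OC)cc(O)c(C(=O)/C=C/c4ccc(O)cc4)c3O)c1)CC2=O | intermediate
11 | (2S)-5-hydroxy-2-[3-[(2S)-5-hydroxy-2-(4-hydroxyphenyl)-7-methoxy-4-oxochroman-6-yl]-4-methoxyphenyl]-7-methoxychroman-4-one | COc1cc(O)c2c(c1)O[C@H](c1ccc(OC)c(-c3c(OC)cc4c(c3O)C(=O)C[C@@H](c3ccc(O)cc3)O4)c1)CC2=O | target

## Step count and risks

Total: 7 steps. Longest linear sequence: 6 steps (1 → 2 → 5 → 7 → 8 → 9 → 11).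

**Step 7 (the new double cyclisation).** Three things can go wrong:
- The unit 2 enone, deactivated by its 4-hydroxyphenyl group, may close slowly.
- Per-site selectivity may be too low. At 95:5 per site, statistical amplification gives about 90% (2S,2''S), under 1% (2R,2''R) and about 10% of the mixed diastereomers, which must be separated.
- Unit 2 may close through the aryl-flanked phenol, giving the 8''-linked isomer.

The fallback is known chemistry, sets out from 9 and comes back at 11. Compound 9 is heated with NaOAc in EtOH, the classical chalcone-to-flavanone isomerisation, to give the bis-flavanone as a mixture of its C2/C2'' stereoisomers F1. Preparative HPLC on amylose tris(3,5-dimethylphenylcarbamate) then delivers the (2S,2''S) isomer 11. The other stereoisomers and any 8''-linked isomer are reopened to 9 with aqueous KOH and recycled.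

**Step 5 (hindered Suzuki coupling with two enones present).** The risks are protodeboronation of 4 and slow coupling of the large, di-ortho-substituted iodochalcone. The fallback sets out from 5 and 4 and comes back at 8. It forms the biaryl one stage earlier, before the second enone exists. The smaller iodo ketone 5 is coupled with 4 (Pd(OAc)2, 2-dicyclohexylphosphino-2',6'-dimethoxybiphenyl, K3PO4, PhMe/H2O, 80 °C) to give (E)-3-[3-[3-acetyl-6-methoxy-2,4-bis(methoxymethoxy)phenyl]-4-methoxyphenyl]-1-[4-methoxy-2,6-bis(methoxymethoxy)phenyl]prop-2-en-1-one F2. Claisen–Schmidt condensation of its acetyl group with excess 6 (KOH, EtOH, 25 °C) then gives 8.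

**Step 6 (MOM removal without ring closure).** The risks are premature, racemic cyclisation in acid and slow loss of the aryl-flanked MOM group. The fallback sets out from 8 and comes back at 9. It stops trying to prevent cyclisation and reverses it instead. Compound 8 is deprotected to completion under forcing conditions (methanolic HCl, 55 °C), giving material that is largely ring-closed, namely the stereoisomer mixture of the bis-flavanone F3. This crude is dissolved in 10% aqueous KOH/EtOH at 25 °C, which opens both pyranone rings to the chalcone phenolate. It is then poured into ice-cold dilute HCl, and the yellow open bis-chalcone 9 is filtered off at once.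

## Further compounds

F1 | step 7 | bis-flavanone of the target constitution as a mixture of its C2/C2'' stereoisomers | COc1cc(O)c2c(c1)OC(c1ccc(OC)c(-c3c(OC)cc4c(c3O)C(=O)CC(c3ccc(O)cc3)O4)c1)CC2=O
F2 | step 5 | (E)-3-[3-[3-acetyl-6-methoxy-2,4-bis(methoxymethoxy)phenyl]-4-methoxyphenyl]-1-[4-methoxy-2,6-bis(methoxymethoxy)phenyl]prop-2-en-1-one | COCOc1cc(OC)cc(OCOC)c1C(=O)/C=C/c1ccc(OC)c(-c2c(OC)cc(OCOC)c(C(C)=O)c2OCOC)c1
F3 | step 6 | bis-flavanone of the target constitution as a mixture of its C2/C2'' stereoisomers, formed during forced deprotection | COc1cc(O)c2c(c1)OC(c1ccc(OC)c(-c3c(OC)cc4c(c3O)C(=O)CC(c3ccc(O)cc3)O4)c1)CC2=O
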